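## Retrosynthetic overview

1. The target comes from its C3 silyl ether. The ten-membered carbocycle is opened at C7–C8: a ketyl radical from a C8 aldehyde adds to C7 of a preformed 3-(acetoxymethyl)butenolide, loss of acetate unveils the exo-methylene, and the C8 alkoxide takes the isobutyryl group.
2. The seco aldehyde comes from a C3–C4 Nozaki–Hiyama–Kishi union of an epoxy aldehyde (C8–C3) with a (Z)-iodoalkenyl butenolide (C4–C7, C11–C13).
3. The epoxy aldehyde comes from but-3-yn-1-ol by carboalumination/oxirane opening, Shi epoxidation and oxidation.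
4. The iodo butenolide comes from acrolein and propyne by asymmetric alkynylation, trans-hydroalumination/iodination, acrylate esterification and ring-closing metathesis.
5. Ring order: oxirane first, then the butenolide (lactone ring), the ten-membered carbocycle last.

Assumption: atoms carry germacrane numbers (C1/C10 epoxide, C3 carbinol, C4=C5 Z-alkene, C6 lactone carbinol, C7 ring fusion, C8 ester carbinol, C11=C13 methylene, C12 lactone carbonyl), which makes the target (1S,3S,6R,7R,8R,10S); the ent-Shi ketone, ProPhenol and the Kishi sulfonamide ligand are taken as available reagents.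

## Route

Step 1
Reactants: 1 but-3-yn-1-ol
Product: 2 triethyl(but-3-yn-1-yloxy)silane
Conditions: TESCl, imidazole, CH2Cl2, 0 °C to rt
Reagents that add atoms: chlorotriethylsilane, CC[Si](Cl)(CC)CC
Why: Imidazole-promoted silylation (silyl ether protection) of the primary alcohol gives a triethylsilyl ether that survives the organometallic steps and can later be oxidised directly; no stereocentre is formed.

Step 2
Reactants: 2 triethyl(but-3-yn-1-yloxy)silane, 3 oxirane
Product: 6 (E)-4-methyl-6-(triethylsilyloxy)hex-3-en-1-ol, via alkenyldimethylalane 4 (not isolated), via lithium alkenylalanate 5 (not isolated)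
Conditions: Me3Al (2 equiv), Cp2ZrCl2 (0.25 equiv), CH2Cl2, 0 °C to rt; then n-BuLi, hexane/THF, −78 °C; then oxirane, −78 °C to rt
Reagents that add atoms: trimethylaluminium, C[Al](C)C
Why: Negishi zirconium-catalysed carboalumination adds methyl and aluminium syn across the terminal alkyne (methyl to the internal carbon), and the derived lithium alanate opens oxirane with retention at the alkenyl carbon, so only the E trisubstituted alkene forms.

Step 3
Reactants: 6 (E)-4-methyl-6-(triethylsilyloxy)hex-3-en-1-ol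
Product: 7 2-[(2S,3S)-3-methyl-3-[2-(triethylsilyloxy)ethyl]oxiran-2-yl]ethan-1-ol
Conditions: ent-Shi ketone (L-fructose-derived, 0.3 equiv), Oxone (2KHSO5·KHSO4·K2SO4), K2CO3, Bu4NHSO4, MeCN/CH2(OMe)2/aq. Na2B4O7 buffer, 0 °C
Reagents that add atoms: potassium peroxymonosulfate, [K+].[O-]S(=O)(=O)OO
Why: Shi asymmetric epoxidation, in which the dioxirane of the L-fructose-derived ketone attacks the isolated E-trisubstituted alkene through the spiro transition state from the face that gives the (S,S)-trans-epoxide, sets C1 and C10 under reagent control.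

Step 4
Reactants: 7 2-[(2S,3S)-3-methyl-3-[2-(triethylsilyloxy)ethyl]oxiran-2-yl]ethan-1-ol
Product: 8 2-[(2S,3S)-3-methyl-3-[2-(triethylsilyloxy)ethyl]oxiran-2-yl]acetaldehyde
Conditions: Dess–Martin periodinane, NaHCO3, CH2Cl2, 0 °C
Reagents that add atoms: none
Why: Dess–Martin oxidation under buffered, non-basic conditions gives the β,γ-epoxy aldehyde without base-induced opening of the epoxide; no stereocentre is touched.

Step 5
Reactants: 9 prop-2-enal (acrolein), 10 propyne
Product: 12 (3S)-hex-1-en-4-yn-3-ol, via methyl(prop-1-ynyl)zinc 11 (not isolated)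
Conditions: Me2Zn (3 equiv), (R,R)-ProPhenol (10 mol %), Ph3PO (20 mol %), toluene, 0 to 4 °C, slow addition of acrolein
Reagents that add atoms: none
Why: Trost-type asymmetric alkynylation of an enal, in which the catalyst formed from Me2Zn and ProPhenol binds both the aldehyde and the alkynylzinc and delivers the propynyl group to one carbonyl face, sets the C6 carbinol as S.

Step 6
Reactants: 12 (3S)-hex-1-en-4-yn-3-ol
Product: 14 (3S,4Z)-5-iodohexa-1,4-dien-3-ol, via cyclic alkenylalanate 13 (not isolated)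
Conditions: NaAlH2(OCH2CH2OMe)2 (Red-Al), THF, 0 °C to rt; then EtOAc; then I2, −78 °C
Reagents that add atoms: iodine, II
Why: Hydroxyl-directed trans-hydroalumination of the propargylic alcohol (Corey-type Red-Al reduction) puts hydrogen on C5 and aluminium on C4 in a five-membered alanate, and iodinolysis with retention gives only the Z-alkenyl iodide with iodine cis to the carbinol carbon.

Step 7
Reactants: 14 (3S,4Z)-5-iodohexa-1,4-dien-3-ol, 15 2-(bromomethyl)prop-2-enoic acid
Product: 17 (3S,4Z)-5-iodohexa-1,4-dien-3-yl 2-(acetoxymethyl)prop-2-enoate, via bromomethylacrylate ester 16 (not isolated)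
Conditions: DCC, DMAP (cat.), CH2Cl2, 0 °C; then Bu4NOAc, rt
Reagents that add atoms: tetrabutylammonium acetate, CC(=O)[O-].CCCC[N+](CCCC)(CCCC)CCCC
Why: Steglich esterification acylates the hydroxyl oxygen so C6 keeps its configuration, and acetate then displaces the allylic bromide (SN2 or the degenerate SN2') to install the leaving group needed in the ring closure.

Step 8
Reactants: 17 (3S,4Z)-5-iodohexa-1,4-dien-3-yl 2-(acetoxymethyl)prop-2-enoate
Product: 18 [(5S)-5-[(1Z)-2-iodoprop-1-en-1-yl]-2-oxo-2,5-dihydrofuran-3-yl]methyl acetate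
Conditions: second-generation Hoveyda–Grubbs catalyst (H2IMes)Cl2Ru=CH(C6H4-2-OiPr) (5 mol %), toluene, 80 °C
Reagents that add atoms: none
Why: Ring-closing metathesis between the vinyl group and the 1,1-disubstituted acrylate closes the five-membered butenolide with loss of ethene, while the trisubstituted iodoalkene is too hindered to engage and C6 is untouched.

Step 9
Reactants: 8 2-[(2S,3S)-3-methyl-3-[2-(triethylsilyloxy)ethyl]oxiran-2-yl]acetaldehyde, 18 [(5S)-5-[(1Z)-2-iodoprop-1-en-1-yl]-2-oxo-2,5-dihydrofuran-3-yl]methyl acetate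
Product: 20 [(5R)-5-[(1Z,3S)-3-hydroxy-2-methyl-4-[(2S,3S)-3-methyl-3-[2-(triethylsilyloxy)ethyl]oxiran-2-yl]but-1-en-1-yl]-2-oxo-2,5-dihydrofuran-3-yl]methyl acetate, via alkenylchromium dichloride 19 (not isolated)
Conditions: CrCl2 (4 equiv), NiCl2 (2 mol %), N-[2-(4-isopropyl-4,5-dihydrooxazol-2-yl)-6-methylphenyl]methanesulfonamide (Kishi ligand, 4.4 equiv, the enantiomer chosen for the required aldehyde face), Et3N, THF, rt
Reagents that add atoms: none
Why: Nozaki–Hiyama–Kishi coupling, in which zerovalent nickel inserts into the C–I bond with retention of the Z geometry, transmetalation gives the alkenylchromium species and its ligand-controlled addition to the re face of the aldehyde sets C3 as S (the C6 descriptor changes from S to R only because the iodine is replaced).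

Step 10
Reactants: 20 the C3 alcohol from step 9
Product: 21 [(5R)-5-[(1Z,3S)-2-methyl-4-[(2S,3S)-3-methyl-3-[2-(triethylsilyloxy)ethyl]oxiran-2-yl]-3-(triethylsilyloxy)but-1-en-1-yl]-2-oxo-2,5-dihydrofuran-3-yl]methyl acetate
Conditions: TESCl, imidazole, DMF, 0 °C
Reagents that add atoms: chlorotriethylsilane, CC[Si](Cl)(CC)CC
Why: Silyl ether protection of the secondary allylic alcohol under mild conditions that leave the epoxide, the lactone and the allylic acetate alone; no stereocentre is touched.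

Step 11
Reactants: 21 the bis(triethylsilyl) ether from step 10
Product: 22 [(5R)-5-[(1Z,3S)-2-methyl-4-[(2S,3S)-3-methyl-3-(2-oxoethyl)oxiran-2-yl]-3-(triethylsilyloxy)but-1-en-1-yl]-2-oxo-2,5-dihydrofuran-3-yl]methyl acetate
Conditions: (COCl)2, DMSO, CH2Cl2, −78 to −40 °C; then Et3N, −78 to 0 °C
Reagents that add atoms: none
Why: Swern oxidation with in situ desilylation, in which a primary triethylsilyl ether is cleaved and oxidised while the secondary one stays, gives the C8 aldehyde in one operation.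

Step 12
Reactants: 22 the seco aldehyde from step 11, 23 2-methylpropanoyl chloride
Product: 25 (1S,3S,4Z,6R,7R,8R,10S)-1,10-epoxy-8-(2-methylpropanoyloxy)-3-(triethylsilyloxy)germacra-4,11(13)-dien-12,6-olide, via diiodosamarium C8 alkoxide 24 (not isolated)
Conditions: SmI2 (2.2 equiv, 0.1 M in THF) added over 2 h to 22 (0.002 M in THF), −78 °C; then 2-methylpropanoyl chloride, pyridine, DMAP (cat.), −78 to 0 °C
Reagents that add atoms: none
Why: Proposed new method: SmI2 reduces the C8 aldehyde to a ketyl radical that adds through a ten-membered transition state to C7, the β-carbon of the butenolide (closest known chemistry: SmI2 ketyl–olefin cyclisations onto α,β-unsaturated lactones and radical addition/β-elimination allylations with 2-(acyloxymethyl)acrylates), the C11 radical is reduced by the second equivalent to the trivalent samarium enolate, which expels acetate (E1cB) to give the 11(13)-methylene and makes the addition irreversible; attack on the butenolide face opposite the C6–C5 bond gives the trans-fused lactone (7R), reaction of the ketyl with its O–Sm bond anti to the C7–C11 bond and C9 anti to C6 is predicted to give 8R, and the C8 samarium alkoxide is acylated in the same flask.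

Step 13
Reactants: 25 the C3 triethylsilyl ether from step 12
Product: 26 (1S,3S,4Z,6R,7R,8R,10S)-1,10-epoxy-3-hydroxy-8-(2-methylpropanoyloxy)germacra-4,11(13)-dien-12,6-olide (target)
Conditions: HF·pyridine, pyridine, THF, 0 °C
Reagents that add atoms: none
Why: Pyridine-buffered fluoride desilylation cleaves the secondary silyl ether without opening the acid-sensitive epoxide or adding to the methylene lactone; no stereocentre is touched.

## Compound list

1 | but-3-yn-1-ol | C#CCCO | starting material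
2 | triethyl(but-3-yn-1-yloxy)silane | C#CCCO[Si](CC)(CC)CC | intermediate
3 | oxirane | C1CO1 | starting material
4 | dimethyl[(E)-2-methyl-4-(triethylsilyloxy)but-1-en-1-yl]alane | C[Al](C)/C=C(\C)CCO[Si](CC)(CC)CC | intermediate
5 | lithium butyl(dimethyl)[(E)-2-methyl-4-(triethylsilyloxy)but-1-en-1-yl]alanate | [Li+].CCCC[Al-](C)(C)/C=C(\C)CCO[Si](CC)(CC)CC | intermediate
6 | (E)-4-methyl-6-(triethylsilyloxy)hex-3-en-1-ol | OCC/C=C(\C)CCO[Si](CC)(CC)CC | intermediate
7 | 2-[(2S,3S)-3-methyl-3-[2-(triethylsilyloxy)ethyl]oxiran-2-yl]ethan-1-ol | OCC[C@@H]1O[C@@]1(C)CCO[Si](CC)(CC)CC | intermediate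
8 | 2-[(2S,3S)-3-methyl-3-[2-(triethylsilyloxy)ethyl]oxiran-2-yl]acetaldehyde | O=CC[C@@H]1O[C@@]1(C)CCO[Si](CC)(CC)CC | intermediate
9 | prop-2-enal (acrolein) | C=CC=O | starting material
10 | propyne | CC#C | starting material
11 | methyl(prop-1-ynyl)zinc | CC#C[Zn]C | intermediate
12 | (3S)-hex-1-en-4-yn-3-ol | C=C[C@H](O)C#CC | intermediate
13 | sodium (5S)-2,2-bis(2-methoxyethoxy)-3-methyl-5-vinyl-2,5-dihydro-1,2-oxaluminol-2-uide (cyclic alkenylalanate) | [Na+].COCCO[Al-]1(OCCOC)O[C@@H](C=C)C=C1C | intermediate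
14 | (3S,4Z)-5-iodohexa-1,4-dien-3-ol | C=C[C@H](O)/C=C(/C)I | intermediate
15 | 2-(bromomethyl)prop-2-enoic acid | C=C(CBr)C(=O)O | starting material
16 | (3S,4Z)-5-iodohexa-1,4-dien-3-yl 2-(bromomethyl)prop-2-enoate | C=C(CBr)C(=O)O[C@@H](C=C)/C=C(/C)I | intermediate
17 | (3S,4Z)-5-iodohexa-1,4-dien-3-yl 2-(acetoxymethyl)prop-2-enoate | C=C(COC(C)=O)C(=O)O[C@@H](C=C)/C=C(/C)I | intermediate
18 | [(5S)-5-[(1Z)-2-iodoprop-1-en-1-yl]-2-oxo-2,5-dihydrofuran-3-yl]methyl acetate | CC(=O)OCC1=C[C@@H](/C=C(/C)I)OC1=O | intermediate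
19 | [(5S)-5-[(1Z)-2-(dichlorochromio)prop-1-en-1-yl]-2-oxo-2,5-dihydrofuran-3-yl]methyl acetate | CC(=O)OCC1=C[C@@H](/C=C(/C)[Cr](Cl)Cl)OC1=O | intermediate
20 | [(5R)-5-[(1Z,3S)-3-hydroxy-2-methyl-4-[(2S,3S)-3-methyl-3-[2-(triethylsilyloxy)ethyl]oxiran-2-yl]but-1-en-1-yl]-2-oxo-2,5-dihydrofuran-3-yl]methyl acetate | CC(=O)OCC1=C[C@H](OC1=O)/C=C(/C)[C@@H](O)C[C@@H]2O[C@@]2(C)CCO[Si](CC)(CC)CC | intermediate
21 | [(5R)-5-[(1Z,3S)-2-methyl-4-[(2S,3S)-3-methyl-3-[2-(triethylsilyloxy)ethyl]oxiran-2-yl]-3-(triethylsilyloxy)but-1-en-1-yl]-2-oxo-2,5-dihydrofuran-3-yl]methyl acetate | CC(=O)OCC1=C[C@H](OC1=O)/C=C(/C)[C@@H](O[Si](CC)(CC)CC)C[C@@H]2O[C@@]2(C)CCO[Si](CC)(CC)CC | intermediate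
22 | [(5R)-5-[(1Z,3S)-2-methyl-4-[(2S,3S)-3-methyl-3-(2-oxoethyl)oxiran-2-yl]-3-(triethylsilyloxy)but-1-en-1-yl]-2-oxo-2,5-dihydrofuran-3-yl]methyl acetate | CC(=O)OCC1=C[C@H](OC1=O)/C=C(/C)[C@@H](O[Si](CC)(CC)CC)C[C@@H]2O[C@@]2(C)CC=O | intermediate
23 | 2-methylpropanoyl chloride | CC(C)C(Cl)=O | starting material
24 | C8 diiodosamarium alkoxide of 8-O-deacyl-25 (same spatial arrangement at every centre as 25) | C=C1C(=O)O[C@@H]2/C=C(/C)[C@@H](O[Si](CC)(CC)CC)C[C@@H]3O[C@@]3(C)C[C@@H](O[Sm](I)I)[C@@H]12 | intermediate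
25 | (1S,3S,4Z,6R,7R,8R,10S)-1,10-epoxy-8-(2-methylpropanoyloxy)-3-(triethylsilyloxy)germacra-4,11(13)-dien-12,6-olide | C=C1C(=O)O[C@@H]2/C=C(/C)[C@@H](O[Si](CC)(CC)CC)C[C@@H]3O[C@@]3(C)C[C@@H](OC(=O)C(C)C)[C@@H]12 | intermediate
26 | (1S,3S,4Z,6R,7R,8R,10S)-1,10-epoxy-3-hydroxy-8-(2-methylpropanoyloxy)germacra-4,11(13)-dien-12,6-olide | C=C1C(=O)O[C@@H]2/C=C(/C)[C@@H](O)C[C@@H]3O[C@@]3(C)C[C@@H](OC(=O)C(C)C)[C@@H]12 | target

## Step count and risks

Total steps: 13. Longest linear sequence: 9 steps (1–4 then 9–13; the other branch, 5–8 then 9–13, is equally long).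

The three steps most likely to fail:

Step 12 (radical ring closure). The ten-membered closure is unprecedented and the ketyl may react through its other face. The fallback sets out from 22: the SmI2 closure is run as in step 12 but quenched with aqueous NH4Cl instead of 23. If the product is the 8-epi alcohol (1S,3S,4Z,6R,7R,8S,10S)-1,10-epoxy-8-hydroxy-3-(triethylsilyloxy)germacra-4,11(13)-dien-12,6-olide F1, a Mitsunobu esterification (2-methylpropanoic acid, PPh3, DIAD, toluene, 0 °C) inverts C8 while installing the ester, and the route is rejoined at 25.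

Step 9 (fragment union). Ligand control at C3 may be weak next to the epoxide. The fallback sets out from 8 and 18: a ligand-free coupling (CrCl2, NiCl2 cat., DMSO, rt) gives 20 mixed with its C3 epimer [(5R)-5-[(1Z,3R)-3-hydroxy-2-methyl-4-[(2S,3S)-3-methyl-3-[2-(triethylsilyloxy)ethyl]oxiran-2-yl]but-1-en-1-yl]-2-oxo-2,5-dihydrofuran-3-yl]methyl acetate F2. The mixture is oxidised (Dess–Martin periodinane, NaHCO3, CH2Cl2, 0 °C) to the Z-enone [(5R)-5-[(1Z)-2-methyl-4-[(2S,3S)-3-methyl-3-[2-(triethylsilyloxy)ethyl]oxiran-2-yl]-3-oxobut-1-en-1-yl]-2-oxo-2,5-dihydrofuran-3-yl]methyl acetate F3. Reduction with (R)-Me-CBS and catecholborane (toluene, −78 °C) then gives the 3S alcohol under reagent control, and the route is rejoined at 20.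

Step 5 (asymmetric alkynylation). Acrolein is small and polymerisable, so the enantiomeric excess may be low.

## Further compounds

F1 | step 12 | (1S,3S,4Z,6R,7R,8S,10S)-1,10-epoxy-8-hydroxy-3-(triethylsilyloxy)germacra-4,11(13)-dien-12,6-olide | C=C1C(=O)O[C@@H]2/C=C(/C)[C@@H](O[Si](CC)(CC)CC)C[C@@H]3O[C@@]3(C)C[C@H](O)[C@@H]12
F2 | step 9 | [(5R)-5-[(1Z,3R)-3-hydroxy-2-methyl-4-[(2S,3S)-3-methyl-3-[2-(triethylsilyloxy)ethyl]oxiran-2-yl]but-1-en-1-yl]-2-oxo-2,5-dihydrofuran-3-yl]methyl acetate | CC(=O)OCC1=C[C@H](OC1=O)/C=C(/C)[C@H](O)C[C@@H]2O[C@@]2(C)CCO[Si](CC)(CC)CC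
F3 | step 9 | [(5R)-5-[(1Z)-2-methyl-4-[(2S,3S)-3-methyl-3-[2-(triethylsilyloxy)ethyl]oxiran-2-yl]-3-oxobut-1-en-1-yl]-2-oxo-2,5-dihydrofuran-3-yl]methyl acetate | CC(=O)OCC1=C[C@H](OC1=O)/C=C(/C)C(=O)C[C@@H]2O[C@@]2(C)CCO[Si](CC)(CC)CC
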